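## Retrosynthetic overview

1. The target is (3R)-6,8-dihydroxy-3-[(9S)-9-hydroxyundecyl]isochroman-1-one (15). The last step saturates a C1'=C2' alkene and removes two benzyl ethers (15 ⇐ 13).
2. Key disconnection (13 ⇐ 5 + 12): C4–C4a and O2–C3 are made together by a Pd(0)/chiral-phosphine arylation–acyloxylation (Heck/Tsuji–Trost annulation) of the terminal (E)-1,3-diene 12 with the ortho-bromobenzoic acid 5. This one step closes the lactone and sets C3.
3. Enabling feature: C3 sits between the benzylic C4H2 and the unfunctionalised C1'H2–C2'H2 of the side chain. With C1'=C2' carried as an alkene, C4–C3–C1'–C2' is a buta-1,3-diene whose CH2 end takes the aryl carbon C4a and whose allyl carbon C3 takes the carboxyl oxygen held ortho on the resorcinol ring.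
4. Dienol 12 ⇐ (S)-1,2-epoxybutane (source of C9') + hept-1-yne, by alkynylation, alkyne zipper and hydrozirconation/vinylation. Acid 5 ⇐ 5-bromoresorcinol, by benzylation, formylation and oxidation.
5. Rings: the benzene ring is bought; the δ-lactone (O2–C3–C4–C4a–C8a–C1) is the only ring formed, in step 7.

Key step: step 7

Remark: lactone atoms are numbered as in isochroman-1-one and side-chain atoms C1'–C11' from C3; the ligand antipode for step 7 is to be fixed by a pilot run with both antipodes, since the sense of induction cannot be taken over from the precedents.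

## Route

Step 1
Reactants: 1 5-bromoresorcinol
Product: 2 1,3-bis(benzyloxy)-5-bromobenzene
Conditions: BnBr (2.3 equiv), K2CO3 (3 equiv), DMF, 60 °C
Reagents that add atoms: benzyl bromide BrCc1ccccc1
Why: Williamson ether synthesis, in which both phenoxides are alkylated by the reactive benzylic bromide; no stereocentre is involved.

Step 2
Reactants: 2 1,3-bis(benzyloxy)-5-bromobenzene
Product: 4 2,4-bis(benzyloxy)-6-bromobenzaldehyde, via iminium chloride 3 (not isolated)
Conditions: POCl3 (1.5 equiv), DMF, 0 → 70 °C; then ice-water
Reagents that add atoms: N,N-dimethylformamide CN(C)C=O; water O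
Why: Vilsmeier–Haack formylation, in which the chloroiminium ion should attack the position para to one benzyloxy group and ortho to the other (next to Br) rather than the more hindered position flanked by both ethers, and the iminium salt is hydrolysed on work-up.

Step 3
Reactants: 4 2,4-bis(benzyloxy)-6-bromobenzaldehyde
Product: 5 2,4-bis(benzyloxy)-6-bromobenzoic acid
Conditions: NaClO2, NaH2PO4, 2-methylbut-2-ene, t-BuOH/THF/H2O, 0 °C → rt
Reagents that add atoms: sodium chlorite [Na+].[O-]Cl=O
Why: Pinnick oxidation, in which chlorous acid oxidises the aldehyde without touching the aryl bromide or the benzyl ethers, while the alkene scavenges the HOCl that could chlorinate the electron-rich ring.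

Step 4
Reactants: 6 hept-1-yne; 7 (S)-1,2-epoxybutane
Product: 9 (3S)-undec-5-yn-3-ol, via lithium heptynide 8 (not isolated)
Conditions: n-BuLi, THF, −78 °C; BF3·OEt2, then 7, −78 °C; aqueous work-up
Reagents that add atoms: none
Why: BF3-promoted acetylide opening of a terminal epoxide, an SN2 attack at the unsubstituted CH2, so the stereocentre of 7 is not touched and becomes C3 (S) of 9 (later C9' of the target).

Step 5
Reactants: 9 (3S)-undec-5-yn-3-ol
Product: 10 (3S)-undec-10-yn-3-ol
Conditions: KH, H2N(CH2)3NH2, 0 °C → rt; then H2O
Reagents that add atoms: none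
Why: Alkyne zipper isomerisation, in which repeated propargyl/allenyl proton shifts walk the triple bond along the chain until it is trapped as the terminal acetylide; migration past the carbinol is blocked by the alkoxide, whose C–H is not acidic, so C3 should keep its configuration.

Step 6
Reactants: 10 (3S)-undec-10-yn-3-ol
Product: 12 (3S,10E)-trideca-10,12-dien-3-ol, via alkenylzirconocene 11 (not isolated)
Conditions: Cp2Zr(H)Cl (2.2 equiv), THF, rt; then CH2=CHBr (1 M in THF), Pd(PPh3)4 (5 mol %), rt; cold 1 M HCl work-up
Reagents that add atoms: vinyl bromide C=CBr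
Why: Hydrozirconation followed by Negishi-type Pd-catalysed alkenyl–alkenyl coupling, in which the first equivalent of the Schwartz reagent turns OH into the zirconium alkoxide, the second adds syn and anti-Markovnikov to the terminal alkyne, and the (E)-alkenylzirconium couples with vinyl bromide with retention of geometry.

Step 7
Reactants: 5 2,4-bis(benzyloxy)-6-bromobenzoic acid; 12 (3S,10E)-trideca-10,12-dien-3-ol
Product: 13 (3S)-6,8-bis(benzyloxy)-3-[(1E,9S)-9-hydroxyundec-1-en-1-yl]isochroman-1-one
Conditions: Pd2(dba)3·CHCl3 (2.5 mol %), chiral sulfinamide–phosphine ligand (Sadphos/TY-Phos type, 6 mol %), Cs2CO3 (2.2 equiv), 1,4-dioxane, 70 °C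
Reagents that add atoms: none
Why: Proposed new method: Pd(0)L* inserts into the C–Br bond of the caesium salt of 5 (the ortho carboxylate then replaces bromide on Pd and frees a site next to the single chiral phosphine), the terminal C12=C13 bond of 12 undergoes migratory insertion with the aryl carbon going to C13H2 and Pd to C12, and the syn,syn-η3-allyl complex over C12–C10 is closed at C12 by the carboxylate oxygen, which releases Pd(0). The closest known reaction types are the racemic Pd-catalysed heteroannulation of 1,3-dienes with ortho-iodobenzoic acids to 3-alkenyl-3,4-dihydroisocoumarins and the enantioselective Heck/Tsuji–Trost annulation of 1,3-dienes with ortho-halophenols and ortho-haloanilines under chiral monophosphines, so that only enantiocontrol with a carboxylate as the ring-closing nucleophile is untested. The δ-lactone closes by 6-exo attack of O on the proximal allyl terminus, the distal terminus C10 being out of reach because it would need an eight-membered ring. C3 is the only new stereocentre and is under catalyst control: the ligand chooses the face of C12=C13 in the insertion and the stereospecific C–O closure anti to Pd hands this choice on to carbon, while the carbinol of 12, nine bonds away, should have no say. The step needs aryl delivery to the CH2 terminus, O-attack at C12 and one alkene geometry; the first two are secured by the unhindered monosubstituted alkene and by the ortho tether, the third by the (E)-purity of 12, because an anti-substituted allyl from a (Z)-diene could change the Pd face at C12 by η3–η1–η3 isomerisation before closure.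

Step 8
Reactants: 13 (3S)-6,8-bis(benzyloxy)-3-[(1E,9S)-9-hydroxyundec-1-en-1-yl]isochroman-1-one
Product: 15 (3R)-6,8-dihydroxy-3-[(9S)-9-hydroxyundecyl]isochroman-1-one, via saturated dibenzyl ether 14 (not isolated)
Conditions: H2 (1 atm), 5 % Pt/C, EtOAc, rt; then 20 % Pd(OH)2/C, EtOH, H2 (1 atm), rt
Reagents that add atoms: none
Why: Heterogeneous hydrogenation then hydrogenolysis, with Pt chosen for the C=C because it causes little double-bond migration and little allylic C–O cleavage at C3, after which Pd(OH)2 cleaves both aryl benzyl ethers; no stereocentre is formed and C3 and C9' are untouched (the descriptor at C3 changes from S to R only because the side-chain priority changes).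

## Compound list

1 | 5-bromoresorcinol (5-bromobenzene-1,3-diol) | Oc1cc(O)cc(Br)c1 | starting material
2 | 1,3-bis(benzyloxy)-5-bromobenzene | Brc1cc(OCc2ccccc2)cc(OCc2ccccc2)c1 | intermediate
3 | N-[2,4-bis(benzyloxy)-6-bromobenzylidene]-N-methylmethanaminium chloride (not isolated) | C[N+](C)=Cc1c(Br)cc(OCc2ccccc2)cc1OCc1ccccc1.[Cl-] | intermediate
4 | 2,4-bis(benzyloxy)-6-bromobenzaldehyde | O=Cc1c(Br)cc(OCc2ccccc2)cc1OCc1ccccc1 | intermediate
5 | 2,4-bis(benzyloxy)-6-bromobenzoic acid | OC(=O)c1c(Br)cc(OCc2ccccc2)cc1OCc1ccccc1 | intermediate
6 | hept-1-yne | C#CCCCCC | starting material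
7 | (S)-1,2-epoxybutane ((2S)-2-ethyloxirane) | CC[C@H]1CO1 | starting material
8 | lithium hept-1-yn-1-ide (not isolated) | [Li]C#CCCCCC | intermediate
9 | (3S)-undec-5-yn-3-ol | CC[C@H](O)CC#CCCCCC | intermediate
10 | (3S)-undec-10-yn-3-ol | CC[C@H](O)CCCCCCC#C | intermediate
11 | chlorobis(cyclopentadienyl)[(1E,9S)-9-{[chlorobis(cyclopentadienyl)zirconio]oxy}undec-1-en-1-yl]zirconium (not isolated; Cp rings written σ-bonded in the SMILES) | CC[C@H](O[Zr](Cl)(C1C=CC=C1)C1C=CC=C1)CCCCCC/C=C/[Zr](Cl)(C1C=CC=C1)C1C=CC=C1 | intermediate
12 | (3S,10E)-trideca-10,12-dien-3-ol | CC[C@H](O)CCCCCC/C=C/C=C | intermediate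
13 | (3S)-6,8-bis(benzyloxy)-3-[(1E,9S)-9-hydroxyundec-1-en-1-yl]isochroman-1-one | CC[C@H](O)CCCCCC/C=C/[C@@H]1Cc2cc(OCc3ccccc3)cc(OCc3ccccc3)c2C(=O)O1 | intermediate
14 | (3R)-6,8-bis(benzyloxy)-3-[(9S)-9-hydroxyundecyl]isochroman-1-one (not isolated) | CC[C@H](O)CCCCCCCC[C@@H]1Cc2cc(OCc3ccccc3)cc(OCc3ccccc3)c2C(=O)O1 | intermediate
15 | (3R)-6,8-dihydroxy-3-[(9S)-9-hydroxyundecyl]isochroman-1-one | CC[C@H](O)CCCCCCCC[C@@H]1Cc2cc(O)cc(O)c2C(=O)O1 | target

## Summary

Total step count: 8.
Longest linear sequence: 5 steps (steps 1, 2, 3, 7, 8; the branch through steps 4, 5, 6, 7, 8 is equally long).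

## Steps most likely to fail

Step 7 (Proposed new method). What may go wrong: insufficient facial control in the migratory insertion; re-ionisation of the allylic lactone C3–O bond by Pd(0), with epimerisation at C3 or elimination to a diene acid; protodecarboxylation of the aryl-palladium carboxylate before the diene inserts. The fallback uses known chemistry only: the C3–O bond is carried in an enantiopure terminal epoxide, the aryl–CH2 bond is formed by epoxide opening, and the ring is closed by lactonisation. It sets out from 7 and 5 and returns at 14. Non-8-en-1-ylmagnesium bromide F1 (from 9-bromonon-1-ene and Mg) would open 7 at CH2 under CuI catalysis to give (3S)-tridec-12-en-3-ol F2. Epoxidation with mCPBA would give (3S)-11-(oxiran-2-yl)undecan-3-ol F3 as both epimers at the oxirane carbon. Hydrolytic kinetic resolution with the antipode of the chiral (salen)Co(III) catalyst that hydrolyses the (2S)-oxirane epimer would leave (3S)-11-[(2R)-oxiran-2-yl]undecan-3-ol F4. Acid 5 would be esterified (MeI, K2CO3, DMF) to methyl 2,4-bis(benzyloxy)-6-bromobenzoate F5, and Br/Mg exchange with i-PrMgCl·LiCl (THF, −20 °C) would give [3,5-bis(benzyloxy)-2-(methoxycarbonyl)phenyl]magnesium chloride F6. With catalytic CuI, F6 would open F4 (its hydroxyl first converted into the magnesium alkoxide with one equivalent of i-PrMgCl) at the terminal carbon, and the secondary alkoxide would close on the ortho ester to give 14, with the (R) centre of the epoxide carried over unchanged as C3. Compound 14 would then be hydrogenolysed to 15 as in the second stage of step 8.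

Step 8. What may go wrong: double-bond migration towards C3/C4 on the metal surface before saturation (loss of configuration at C3); hydrogenolysis of the allylic C3–O bond with ring opening; incomplete cleavage of the benzyl ethers. The fallback avoids metal-surface hydrogen altogether. It sets out from 13 and returns at 15. The C=C bond would be reduced with diimide (2-nitrobenzenesulfonyl hydrazide, Et3N, CH2Cl2, rt), a concerted metal-free hydrogen transfer that can neither move the double bond nor cleave C–O, and 14 would be isolated. The benzyl ethers would then be removed by Lewis-acid cleavage (BCl3, pentamethylbenzene, CH2Cl2, −78 °C) to give 15. No new compound is made on this way.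

Step 6. What may go wrong: incomplete hydrozirconation in the presence of the zirconium alkoxide; protonolysis of the alkenylzirconium to the terminal alkene; loss of volatile vinyl bromide and homocoupling in the Pd step. The fallback builds the (E)-diene by cheletropic SO2 extrusion and forms the carbinol C–C bond last. It sets out from 7 and returns at 12. 3-Sulfolene would be deprotonated (LiHMDS, THF/DMPU, −78 °C) in the presence of excess 1,5-dibromopentane to give 2-(5-bromopentyl)-2,5-dihydrothiophene 1,1-dioxide F7. Heating (toluene, pyridine, 110 °C) would extrude SO2 with outward rotation of the alkyl group to give (E)-9-bromonona-1,3-diene F8. Its Grignard reagent, (E)-nona-6,8-dien-1-ylmagnesium bromide F9, would open 7 at CH2 under CuI catalysis (THF, −30 °C) to give 12 with the (S) carbinol centre intact.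

## Further compounds

F1 | step 7 | non-8-en-1-ylmagnesium bromide | C=CCCCCCCC[Mg]Br
F2 | step 7 | (3S)-tridec-12-en-3-ol | CC[C@H](O)CCCCCCCCC=C
F3 | step 7 | (3S)-11-(oxiran-2-yl)undecan-3-ol (both epimers at the oxirane carbon) | CC[C@H](O)CCCCCCCCC1CO1
F4 | step 7 | (3S)-11-[(2R)-oxiran-2-yl]undecan-3-ol | CC[C@H](O)CCCCCCCC[C@@H]1CO1
F5 | step 7 | methyl 2,4-bis(benzyloxy)-6-bromobenzoate | COC(=O)c1c(Br)cc(OCc2ccccc2)cc1OCc1ccccc1
F6 | step 7 | [3,5-bis(benzyloxy)-2-(methoxycarbonyl)phenyl]magnesium chloride | COC(=O)c1c([Mg]Cl)cc(OCc2ccccc2)cc1OCc1ccccc1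
F0 | step 8 | none | none
F7 | step 6 | 2-(5-bromopentyl)-2,5-dihydrothiophene 1,1-dioxide | BrCCCCCC1C=CCS1(=O)=O
F8 | step 6 | (E)-9-bromonona-1,3-diene | BrCCCCC/C=C/C=C
F9 | step 6 | (E)-nona-6,8-dien-1-ylmagnesium bromide | Br[Mg]CCCCC/C=C/C=C
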